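**Plan**

- Labels (terpenoid numbering): ring B = C5(H, isopropenyl)–C6H2–C7(=O)–C8(ar)–C9(ar)–C10(CH3, chain C1–C2–C3O2H); isopropenyl = C4(=C18H2)–C19H3; arene C11(OH), C12(OH), C13(iPr), C14(OH).
- Retrosynthesis: (i) C3 is rebonded to C4 with C18 as CH2OMs (Grob retron), hiding the acid and the isopropenyl group in a temporary cyclohexanone ring A (C10, C1–C5); (ii) C5–C6 and C4–C18 are cut together (Michael addition of the C8-acetyl CH3 to the enone C3(=O)–C4=C5, enolate trapped by CH2O); (iii) C7–C8 (acetyl from ArBr); (iv) C10–C1 and C4=C5 (Robinson annulation of a 2-arylpropanal with ethyl vinyl ketone); (v) aryl–C10, aryl–Br, aryl–iPr.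
- Enabling feature: C7=O and the C3 carboxyl are 1,5-related through C6–C5–C4, and the isopropenyl on C5 is cis to the acid chain on C10, so the target is an "unzipped" cis-fused A/B Michael adduct.
- Forward order: hexasubstituted arene, then temporary ring A carrying quaternary C10, then ring B (closed last), then fragmentation of ring A.
- Stereochemistry: C10 from the amine-catalysed Michael step of the Robinson annulation (step 7); C5 from substrate control in step 9 (the nucleophile is tethered to the aryl group on C10 and must add cis); the extra C4 centre is erased in step 12.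

Key step: step 9

Remark: 17–19 are carried as a mixture of epimers at the temporary C4 centre (left undefined in the SMILES); of the two pseudoenantiomeric catalysts in step 7, the one that leads to the drawn configuration is taken.

**Route**

Step 1
Reactants: 1 1,2,4-trimethoxybenzene
Product: 3 2-(2,3,6-trimethoxyphenyl)propan-2-ol, via 2,3,6-trimethoxyphenyllithium 2 (not isolated)
Conditions: n-BuLi, THF, 0 °C to rt; acetone, −78 °C to rt; H2O
Reagents that add atoms: acetone CC(C)=O
Why: Directed ortho-metalation should occur at the C–H flanked by two methoxy groups (future C13), and the aryllithium adds 1,2 to acetone.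

Step 2
Reactants: 3 2-(2,3,6-trimethoxyphenyl)propan-2-ol
Product: 4 1,2,4-trimethoxy-3-(propan-2-yl)benzene
Conditions: Et3SiH, TFA, CH2Cl2, 0 °C to rt
Reagents that add atoms: none
Why: Ionic hydrogenation: the tertiary benzylic alcohol flanked by two OMe groups ionises in TFA and the cation is reduced by the silane.

Step 3
Reactants: 4 1,2,4-trimethoxy-3-(propan-2-yl)benzene
Product: 5 1-bromo-2,4,5-trimethoxy-3-(propan-2-yl)benzene
Conditions: NBS, MeCN, 0 °C to rt
Reagents that add atoms: N-bromosuccinimide O=C1CCC(=O)N1Br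
Why: Electrophilic aromatic bromination should go para to one methoxy group and ortho to another (future C8), the usual site of substitution in 1,2,4-trialkoxybenzenes.

Step 4
Reactants: 5 1-bromo-2,4,5-trimethoxy-3-(propan-2-yl)benzene
Product: 7 1-[2-bromo-3,5,6-trimethoxy-4-(propan-2-yl)phenyl]ethan-1-one, via aryllithium 6 (not isolated)
Conditions: LiTMP, THF, −78 °C; N-methoxy-N-methylacetamide, −78 to 0 °C; H2O
Reagents that add atoms: N-methoxy-N-methylacetamide CC(=O)N(C)OC
Why: Deprotonative lithiation at the only ring C–H, acidified by the flanking Br and OMe, followed by Weinreb acylation, which stops at the ketone; the low temperature suppresses aryne formation.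

Step 5
Reactants: 7 1-[2-bromo-3,5,6-trimethoxy-4-(propan-2-yl)phenyl]ethan-1-one
Product: 8 2-[2-bromo-3,5,6-trimethoxy-4-(propan-2-yl)phenyl]-2-methyloxirane (racemic)
Conditions: Me3S+ I−, NaH, DMSO/THF, 0 °C to rt
Reagents that add atoms: trimethylsulfonium iodide C[S+](C)C.[I-]
Why: Corey–Chaykovsky epoxidation; the small sulfonium ylide should add to the hindered, non-conjugated aryl ketone and supplies the future C5.

Step 6
Reactants: 8 2-[2-bromo-3,5,6-trimethoxy-4-(propan-2-yl)phenyl]-2-methyloxirane
Product: 9 2-[2-bromo-3,5,6-trimethoxy-4-(propan-2-yl)phenyl]propanal (racemic)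
Conditions: BF3·OEt2 (cat.), CH2Cl2, −78 °C
Reagents that add atoms: none
Why: Meinwald rearrangement: the epoxide opens at the tertiary benzylic carbon and a 1,2-hydride shift gives the aldehyde; the inert bromide cannot trap the cation, and the stereocentre is deliberately left racemic.

Step 7
Reactants: 9 2-[2-bromo-3,5,6-trimethoxy-4-(propan-2-yl)phenyl]propanal, 10 pent-1-en-3-one
Product: 12 (4R)-4-[2-bromo-3,5,6-trimethoxy-4-(propan-2-yl)phenyl]-2,4-dimethylcyclohex-2-en-1-one, via keto aldehyde 11 (not isolated)
Conditions: 9-amino-9-deoxy-epi-quinine or 9-amino-9-deoxy-epi-quinidine (20 mol %, using the one that gives (S)-11), PhCO2H (40 mol %), toluene, rt; then KOH, EtOH, 60 °C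
Reagents that add atoms: none
Why: Organocatalytic asymmetric Robinson annulation: both enantiomers of 9 converge on one enamine, whose catalyst-controlled Michael addition to 10 sets the quaternary C10 as (S)-11, and aldol condensation of the ethyl ketone CH2 onto the non-enolisable aldehyde then gives the 2-methylcyclohexenone (ring A) without touching C10.

Step 8
Reactants: 12 (4R)-4-[2-bromo-3,5,6-trimethoxy-4-(propan-2-yl)phenyl]-2,4-dimethylcyclohex-2-en-1-one
Product: 14 (4R)-4-[2-acetyl-3,5,6-trimethoxy-4-(propan-2-yl)phenyl]-2,4-dimethylcyclohex-2-en-1-one, via ethoxyvinyl enone 13 (not isolated)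
Conditions: Bu3Sn–C(OEt)=CH2, Pd2(dba)3, P(t-Bu)3, CsF, dioxane, 100 °C; then 1 M HCl, THF, rt
Reagents that add atoms: tributyl(1-ethoxyvinyl)stannane CCCC[Sn](CCCC)(CCCC)C(=C)OCC; water O
Why: Stille–Kosugi coupling with an acetyl-anion equivalent, using a bulky electron-rich phosphine for the di-ortho-substituted bromide; the stannane leaves the enone alone and mild acid hydrolyses the enol ether to the methyl ketone (C7, C6).

Step 9
Reactants: 14 (4R)-4-[2-acetyl-3,5,6-trimethoxy-4-(propan-2-yl)phenyl]-2,4-dimethylcyclohex-2-en-1-one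
Product: 17 (4bR,8aR)-8-(hydroxymethyl)-1,3,4-trimethoxy-4b,8-dimethyl-2-(propan-2-yl)-4b,5,6,8,8a,9-hexahydrophenanthrene-7,10-dione (cis-fused; C8 epimers), via acetyl lithium enolate 15 (not isolated), via tricyclic lithium enolate 16 (not isolated)
Conditions: LiHMDS (1.05 equiv), THF, −78 to −30 °C; monomeric CH2O (THF solution), −78 °C; AcOH, −78 °C
Reagents that add atoms: formaldehyde C=O
Why: LiHMDS deprotonates the acetyl CH3 (C6; the more acidic site, helped by lithium chelation to the neighbouring 14-OMe), and enolate 15 adds in a 6-(enolendo)-exo-trig Michael closure to C5 of the 2-methylcyclohexenone, forming the C5–C6 bond and ring B (C5–C6–C7–C8–C9–C10); the resulting tetrasubstituted enolate 16 is trapped at C4 by formaldehyde. The closest known reaction type is the intramolecular Michael addition of a ketone enolate to a cyclohexenone coupled with regiospecific trapping of the new enolate by monomeric formaldehyde. C5 is controlled by the tether: C6 hangs on the aryl group at C10 and can reach the β-carbon only along the axial trajectory on the enone face syn to that aryl group, so the A/B fusion should be cis (H-5 cis to the C10 methyl), which is the relative configuration of the target, while the absolute configuration follows from C10 (step 7). The C4 centre made in the trapping is of no consequence because it becomes sp2 in step 12, and once C4 is quaternary the retro-Michael path is closed. The step needs chemoselective enolisation (methyl ketone over the enone α′-CH2: the dienolate is unproductive and should return by amine-mediated proton exchange while cyclisation drains the acetyl enolate), 1,4- over 1,2-addition (1,2 would require a bridged eight-membered ring), and C4- over C6-hydroxymethylation (trapping at −78 °C before the enolates equilibrate).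

Step 10
Reactants: 17 (4bR,8aR)-8-(hydroxymethyl)-1,3,4-trimethoxy-4b,8-dimethyl-2-(propan-2-yl)-4b,5,6,8,8a,9-hexahydrophenanthrene-7,10-dione
Product: 18 [(4bR,8aR)-1,3,4-trimethoxy-4b,8-dimethyl-7,10-dioxo-2-(propan-2-yl)-4b,5,6,7,8,8a,9,10-octahydrophenanthren-8-yl]methyl methanesulfonate
Conditions: MsCl, Et3N, CH2Cl2, 0 °C
Reagents that add atoms: methanesulfonyl chloride CS(=O)(=O)Cl
Why: Sulfonylation of the primary neopentyl alcohol; C4 carries no hydrogen, so β-elimination is impossible.

Step 11
Reactants: 18 [(4bR,8aR)-1,3,4-trimethoxy-4b,8-dimethyl-7,10-dioxo-2-(propan-2-yl)-4b,5,6,7,8,8a,9,10-octahydrophenanthren-8-yl]methyl methanesulfonate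
Product: 19 [(4bR,8aR)-1,3,4-trihydroxy-4b,8-dimethyl-7,10-dioxo-2-(propan-2-yl)-4b,5,6,7,8,8a,9,10-octahydrophenanthren-8-yl]methyl methanesulfonate
Conditions: BBr3, CH2Cl2, −78 to 0 °C; H2O (under Ar)
Reagents that add atoms: none
Why: Lewis-acid cleavage of the three aryl methyl ethers is done before any alkene exists, so the later isopropenyl group never meets BBr3/HBr; the neopentyl mesylate and both ketones should survive.

Step 12
Reactants: 19 [(4bR,8aR)-1,3,4-trihydroxy-4b,8-dimethyl-7,10-dioxo-2-(propan-2-yl)-4b,5,6,7,8,8a,9,10-octahydrophenanthren-8-yl]methyl methanesulfonate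
Product: 20 3-[(1R,2S)-5,7,8-trihydroxy-1-methyl-4-oxo-6-(propan-2-yl)-2-(prop-1-en-2-yl)-1,2,3,4-tetrahydronaphthalen-1-yl]propanoic acid (CNP0198818.2)
Conditions: NaOH (aq., degassed), THF, rt to 40 °C, Ar; then 1 M HCl, 0 °C (Na2S2O4 in the work-up)
Reagents that add atoms: sodium hydroxide [Na+].[OH-]
Why: Grob-type fragmentation of the β-mesyloxy ketone: hydroxide adds to the C3 ketone and the alkoxide cleaves C3–C4 anti to C18–OMs, giving the carboxylate and the C4=C18 isopropenyl group regiospecifically without a cation; C5 and C10 are untouched, and the H-bonded aryl ketone C7 is not attacked.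

**Compound list**

1 | 1,2,4-trimethoxybenzene | COc1ccc(OC)c(OC)c1 | starting material
2 | 2,3,6-trimethoxyphenyllithium | COc1ccc(OC)c([Li])c1OC | intermediate
3 | 2-(2,3,6-trimethoxyphenyl)propan-2-ol | COc1ccc(OC)c(C(C)(C)O)c1OC | intermediate
4 | 1,2,4-trimethoxy-3-(propan-2-yl)benzene | COc1ccc(OC)c(C(C)C)c1OC | intermediate
5 | 1-bromo-2,4,5-trimethoxy-3-(propan-2-yl)benzene | COc1cc(Br)c(OC)c(C(C)C)c1OC | intermediate
6 | [2-bromo-3,5,6-trimethoxy-4-(propan-2-yl)phenyl]lithium | COc1c([Li])c(Br)c(OC)c(C(C)C)c1OC | intermediate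
7 | 1-[2-bromo-3,5,6-trimethoxy-4-(propan-2-yl)phenyl]ethan-1-one | COc1c(C(C)=O)c(Br)c(OC)c(C(C)C)c1OC | intermediate
8 | 2-[2-bromo-3,5,6-trimethoxy-4-(propan-2-yl)phenyl]-2-methyloxirane (racemic) | COc1c(C2(C)CO2)c(Br)c(OC)c(C(C)C)c1OC | intermediate
9 | 2-[2-bromo-3,5,6-trimethoxy-4-(propan-2-yl)phenyl]propanal (racemic) | COc1c(C(C)C=O)c(Br)c(OC)c(C(C)C)c1OC | intermediate
10 | pent-1-en-3-one (ethyl vinyl ketone) | C=CC(=O)CC | starting material
11 | (2S)-2-[2-bromo-3,5,6-trimethoxy-4-(propan-2-yl)phenyl]-2-methyl-5-oxoheptanal | O=C[C@](C)(c1c(OC)c(OC)c(C(C)C)c(OC)c1Br)CCC(=O)CC | intermediate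
12 | (4R)-4-[2-bromo-3,5,6-trimethoxy-4-(propan-2-yl)phenyl]-2,4-dimethylcyclohex-2-en-1-one | CC1=C[C@](C)(c2c(OC)c(OC)c(C(C)C)c(OC)c2Br)CCC1=O | intermediate
13 | (4R)-4-[2-(1-ethoxyethenyl)-3,5,6-trimethoxy-4-(propan-2-yl)phenyl]-2,4-dimethylcyclohex-2-en-1-one | CC1=C[C@](C)(c2c(OC)c(OC)c(C(C)C)c(OC)c2C(=C)OCC)CCC1=O | intermediate
14 | (4R)-4-[2-acetyl-3,5,6-trimethoxy-4-(propan-2-yl)phenyl]-2,4-dimethylcyclohex-2-en-1-one | CC1=C[C@](C)(c2c(OC)c(OC)c(C(C)C)c(OC)c2C(C)=O)CCC1=O | intermediate
15 | lithium enolate of the acetyl group of 14 | CC1=C[C@](C)(c2c(OC)c(OC)c(C(C)C)c(OC)c2C(=C)O[Li])CCC1=O | intermediate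
16 | cis-fused tricyclic lithium enolate (C3–O–Li, C3=C4) | CC=3[C@@H]1CC(=O)c2c(OC)c(C(C)C)c(OC)c(OC)c2[C@]1(C)CCC=3O[Li] | intermediate
17 | (4bR,8aR)-8-(hydroxymethyl)-1,3,4-trimethoxy-4b,8-dimethyl-2-(propan-2-yl)-4b,5,6,8,8a,9-hexahydrophenanthrene-7,10-dione (C8 epimers) | OCC3(C)[C@@H]1CC(=O)c2c(OC)c(C(C)C)c(OC)c(OC)c2[C@]1(C)CCC3=O | intermediate
18 | [(4bR,8aR)-1,3,4-trimethoxy-4b,8-dimethyl-7,10-dioxo-2-(propan-2-yl)-4b,5,6,7,8,8a,9,10-octahydrophenanthren-8-yl]methyl methanesulfonate (C8 epimers) | CS(=O)(=O)OCC3(C)[C@@H]1CC(=O)c2c(OC)c(C(C)C)c(OC)c(OC)c2[C@]1(C)CCC3=O | intermediate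
19 | [(4bR,8aR)-1,3,4-trihydroxy-4b,8-dimethyl-7,10-dioxo-2-(propan-2-yl)-4b,5,6,7,8,8a,9,10-octahydrophenanthren-8-yl]methyl methanesulfonate (C8 epimers) | CS(=O)(=O)OCC3(C)[C@@H]1CC(=O)c2c(O)c(C(C)C)c(O)c(O)c2[C@]1(C)CCC3=O | intermediate
20 | 3-[(1R,2S)-5,7,8-trihydroxy-1-methyl-4-oxo-6-(propan-2-yl)-2-(prop-1-en-2-yl)-1,2,3,4-tetrahydronaphthalen-1-yl]propanoic acid | C=C(C)[C@@H]1CC(=O)c2c(O)c(C(C)C)c(O)c(O)c2[C@]1(C)CCC(=O)O | target

**Step count and risks**

Total steps: 12. Longest linear sequence: 12 steps (1 to 20); 10 enters at step 7.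

Steps most likely to fail:

1. Step 7. The doubly ortho-substituted α-aryl aldehyde may form its enamine slowly and add with poor facial selectivity, giving low conversion or low enantiomeric purity at C10. Fallback, auxiliary control instead of catalysis: setting out from 9, condensation with (S)-1-phenylethylamine (MgSO4, CH2Cl2) would give the bromo aldehyde N-[(1S)-1-phenylethyl]imine F1 as a mixture of epimers at the benzylic carbon. The secondary enamine tautomer of F1 should add to 10 in a deracemising aza-ene-type Michael reaction (THF, rt to 40 °C) to give the keto aldehyde N-[(1S)-1-phenylethyl]imine F2 with the quaternary centre set by the auxiliary. Hydrolysis of F2 with aqueous acetic acid comes back to the route at 11, which is cyclised to 12 with KOH/EtOH as before; the antipodal amine is taken if the sense of induction requires it.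

2. Step 9. Deprotonation at the enone α′-CH2, proton transfer between the enolates before trapping (hydroxymethylation at C6), or retro-aldol loss of formaldehyde may erode the tandem process. Fallback, Lewis-acid closure without a basic enolate: setting out from 13, which is isolated when the acid treatment of step 8 is left out, TMSOTf in CH2Cl2 at −78 °C should trigger a Mukaiyama-type intramolecular Michael addition of the ethyl enol ether to the silyl-activated enone. Bicarbonate work-up should then give the cis-fused tricyclic trimethylsilyl enol ether F3 with the C7 ketone already unveiled. Lanthanide-triflate-catalysed hydroxymethylation of F3 with aqueous formaldehyde (Yb(OTf)3, THF/H2O) comes back to the route at 17.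

3. Step 8. Oxidative addition and transmetalation at the bromide flanked by OMe and the quaternary-carbon-bearing position may be slow, leading to protodebromination. Fallback, halogen–lithium exchange with the enone masked in the flask: setting out from 12, KH in THF would give the bromo enone potassium dienolate F4. t-BuLi (2 equiv, −78 °C) should then convert F4 into the aryllithium potassium dienolate F5, and F5 is acylated with N-methoxy-N-methylacetamide. Aqueous work-up reprotonates the dienolate and comes back to the route at 14.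

**Further compounds**

F1 | step 7 | bromo aldehyde N-[(1S)-1-phenylethyl]imine | C[C@H](N=CC(C)c1c(OC)c(OC)c(C(C)C)c(OC)c1Br)c1ccccc1
F2 | step 7 | keto aldehyde N-[(1S)-1-phenylethyl]imine | C[C@H](N=C[C@](C)(c1c(OC)c(OC)c(C(C)C)c(OC)c1Br)CCC(=O)CC)c1ccccc1
F3 | step 9 | cis-fused tricyclic trimethylsilyl enol ether | CC=3[C@@H]1CC(=O)c2c(OC)c(C(C)C)c(OC)c(OC)c2[C@]1(C)CCC=3O[Si](C)(C)C
F4 | step 8 | bromo enone potassium dienolate | CC1=C[C@](C)(c2c(OC)c(OC)c(C(C)C)c(OC)c2Br)CC=C1O[K]
F5 | step 8 | aryllithium potassium dienolate | CC1=C[C@](C)(c2c(OC)c(OC)c(C(C)C)c(OC)c2[Li])CC=C1O[K]
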